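**Target check.** Epicalyxin B is a helichrysetin-type chalcone (2′,4′-OH, 6′-OMe) carrying at C3′ (between the two OH groups, para to OMe) the C7 carbon of a 1,7-bis(4-hydroxyphenyl)hept-5-en-3-ol chain. From the SMILES: C7 (bis-benzylic, allylic) is R, C3 (carbinol) is S, and both alkenes are E.

**Assumptions (one line each).**
- Reagents that only deliver protecting groups or heteroatoms are given by name and SMILES inside each step and are not numbered; numbered compounds are skeleton-contributing starting materials, intermediates and the target.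
- The enantiomer of 3,3′-Br2-BINOL that delivers the alkenyl group to the Re face of the o-quinone methide carbon (giving 7R) is fixed by experiment, and the route is written for it.

## Retrosynthetic overview

1. Epicalyxin B ⇒ global desilylation of hexasilyl chalcone 20; the aryl–C(=O) bond comes from the aryllithium of bromide 16 plus p-coumaric Weinreb amide 19.
2. 16 ⇒ silylation and monobromination of resorcinol 14, whose two free ring positions are equivalent, so there is no regiochemical issue.
3. Key disconnection C6–C7: 14 ⇒ racemic o-quinone-methide precursor 6 + (E)-alkenylboronate 13, joined by a new catalytic enantioconvergent alkenylation that sets 7R.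
4. 6 ⇒ directed ortho-lithiation of bis-MOM 5-methoxyresorcinol + 4-(TIPSO)benzaldehyde; 13 ⇒ hydroboration of a homopropargylic ether made by asymmetric propargylation (sets 3S).
5. No rings are formed: all four benzene rings come from commercial aromatics. Order of construction: C3 stereocentre → C6–C7 bond with C7 stereocentre → chalcone acyl bond.

## Forward route

**Step 1**
Reactants: 1, 5-methoxyresorcinol
Product: 2, 1-methoxy-3,5-bis(methoxymethoxy)benzene
Conditions: MOMCl (2.5 equiv), i-Pr2NEt, CH2Cl2, 0 °C → rt
Reagents that add atoms: chloromethyl methyl ether, COCCl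
Why: Standard phenol O-alkylation (MOM acetal formation); the two MOM groups later act as cooperative directed-metalation groups.

**Step 2**
Reactants: 3, 4-hydroxybenzaldehyde
Product: 4, 4-[(triisopropylsilyl)oxy]benzaldehyde
Conditions: TIPSCl, imidazole, DMF, rt
Reagents that add atoms: triisopropylsilyl chloride, CC(C)[Si](Cl)(C(C)C)C(C)C
Why: Phenol silylation; TIPS is chosen because it survives BuLi and the acidic MOM removal and blocks p-quinone-methide formation in step 10.

**Step 3**
Reactants: 2, 1-methoxy-3,5-bis(methoxymethoxy)benzene; 4, 4-[(triisopropylsilyl)oxy]benzaldehyde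
Product: 5, (±)-[4-methoxy-2,6-bis(methoxymethoxy)phenyl]{4-[(triisopropylsilyl)oxy]phenyl}methanol
Conditions: n-BuLi (1.1 equiv), THF, 0 °C, 1 h; then 4, −78 → 0 °C
Reagents that add atoms: none
Why: Directed ortho-metalation occurs at the position flanked by both OMOM groups, and 1,2-addition to the aldehyde gives the racemic benzhydrol (its configuration is erased in step 10).

**Step 4**
Reactants: 5, the bis-MOM benzhydrol
Product: 6, (±)-5-methoxy-2-(methoxy{4-[(triisopropylsilyl)oxy]phenyl}methyl)benzene-1,3-diol
Conditions: HCl (ca. 1 M, from AcCl) in MeOH, 0 °C → rt; NaHCO3 quench; Et3N-deactivated silica; used promptly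
Reagents that add atoms: methanol, CO
Why: Acid-catalysed MOM acetal methanolysis with concurrent SN1 etherification of the highly stabilised benzhydryl cation gives the symmetric o-hydroxybenzyl methyl ether, a latent o-quinone methide; the aryl TIPS ether is acid-stable.

**Step 5**
Reactants: 7, methyl 3-(4-hydroxyphenyl)propanoate
Product: 8, methyl 3-{4-[(tert-butyldimethylsilyl)oxy]phenyl}propanoate
Conditions: TBSCl, imidazole, DMF, rt
Reagents that add atoms: tert-butyldimethylsilyl chloride, CC(C)(C)[Si](C)(C)Cl
Why: Routine phenol silylation.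

**Step 6**
Reactants: 8, the TBS ester
Product: 9, 3-{4-[(tert-butyldimethylsilyl)oxy]phenyl}propanal
Conditions: DIBAL-H (1.1 equiv), CH2Cl2, −78 °C; Rochelle salt
Reagents that add atoms: none
Why: Partial ester reduction through the tetrahedral aluminate, which is stable at −78 °C.

**Step 7**
Reactants: 9, the aldehyde; 10, allenylboronic acid pinacol ester
Product: 11, (3S)-1-{4-[(tert-butyldimethylsilyl)oxy]phenyl}hex-5-yn-3-ol
Conditions: 10 (1.5 equiv), (R)-TRIP (10 mol %), 4 Å MS, toluene, −20 °C
Reagents that add atoms: none (the propargyl unit comes from reactant 10)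
Why: Chiral-phosphoric-acid-catalysed asymmetric propargylation (SE2′ allenylboration through a closed chair transition state); Re-face addition sets 3S (about 90% ee expected for a linear aldehyde), and any minor enantiomer later becomes a diastereomer removable by chromatography.

**Step 8**
Reactants: 11, the homopropargylic alcohol
Product: 12, tert-butyl({(3S)-1-[4-(tert-butyldimethylsilyloxy)phenyl]hex-5-yn-3-yl}oxy)dimethylsilane
Conditions: TBSCl, imidazole, DMF, rt
Reagents that add atoms: tert-butyldimethylsilyl chloride, CC(C)(C)[Si](C)(C)Cl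
Why: Secondary alcohol silylation; this prevents the C3 oxygen from trapping the o-quinone methide in step 10.

**Step 9**
Reactants: 12, the alkyne
Product: 13, diethyl [(1E,4S)-4-[(tert-butyldimethylsilyl)oxy]-6-{4-[(tert-butyldimethylsilyl)oxy]phenyl}hex-1-en-1-yl]boronate
Conditions: (+)-Ipc2BH, THF, −35 → 0 °C; then CH3CHO (excess), 0 → 40 °C; volatiles removed in vacuo; used crude
Reagents that add atoms: diisopinocampheylborane, CC1C(BC2CC3CC(C2C)C3(C)C)CC2CC1C2(C)C; acetaldehyde, CC=O
Why: Brown hydroboration (syn, anti-Markovnikov) gives the (E)-alkenylborane, and acetaldehyde displaces both Ipc groups as α-pinene to leave the diethyl boronate.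

**Step 10**
Reactants: 6, racemic o-hydroxybenzyl methyl ether (1.3 equiv); 13, the alkenylboronate (1.0 equiv)
Product: 14, 2-{(1R,2E,5S)-5-[(tert-butyldimethylsilyl)oxy]-7-[4-(tert-butyldimethylsilyloxy)phenyl]-1-[4-(triisopropylsilyloxy)phenyl]hept-2-en-1-yl}-5-methoxybenzene-1,3-diol
Conditions: the appropriate enantiomer of 3,3′-Br2-BINOL (20 mol %), 4 Å MS, PhCF3, 0 °C → rt; pH 7 buffer work-up
Reagents that add atoms: none
Why: Proposed new method: chiral-biphenol-catalysed enantioconvergent 1,4-alkenylation of a resorcinol-derived o-quinone methide, used as a fragment coupling — the BINOL exchanges the ethoxides of 13 to give a more Lewis-acidic chiral alkenylboronate, which binds a phenolic oxygen of 6 (both OH groups lead to the same o-quinone methide by symmetry), assists loss of MeOH to a boron-bound o-quinone methide with the exocyclic aryl anti to O–B, and the ate complex then transfers the (E)-alkenyl group intramolecularly to the Re face of the planar benzylic carbon through a six-membered chair transition state, forming C6–C7 with retention of alkene geometry and setting 7R from racemic 6 under catalyst control (the remote 3S centre is a spectator); the closest known reaction type is BINOL-catalysed asymmetric addition of simple alkenylboronates to o-quinone methides from mono-phenolic o-hydroxybenzyl ethers (Petasis-type ate-complex transfer), and what is untested is a 2,6-dihydroxy, 2,4,6-trioxygenated substrate and a functionalised chiral alkenylboronate partner.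

**Step 11**
Reactants: 14, the resorcinol
Product: 15, the bis(tert-butyldimethylsilyl) ether of 14 (both ring-A OH groups silylated)
Conditions: TBSOTf (2.5 equiv), 2,6-lutidine, CH2Cl2, −78 → 0 °C
Reagents that add atoms: tert-butyldimethylsilyl triflate, CC(C)(C)[Si](C)(C)OS(=O)(=O)C(F)(F)F
Why: Silylation of hindered phenols with the reactive triflate under non-nucleophilic, non-acidic conditions, which do not affect C7 or the alkene.

**Step 12**
Reactants: 15, the bis-TBS ether
Product: 16, the monobromide of 15 (Br on ring A at the CH between OMe and OTBS)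
Conditions: NBS (1.0 equiv), CH2Cl2, −78 → −20 °C, dark
Reagents that add atoms: N-bromosuccinimide, O=C1CCC(=O)N1Br
Why: Electrophilic aromatic bromination at one of the two equivalent, triply oxygen-activated ring positions, which is far faster than reaction at the unactivated alkene or the mono-oxygenated rings.

**Step 13**
Reactants: 17, 4-[(tert-butyldimethylsilyl)oxy]benzaldehyde; 18, diethyl {2-[methoxy(methyl)amino]-2-oxoethyl}phosphonate
Product: 19, (2E)-3-{4-[(tert-butyldimethylsilyl)oxy]phenyl}-N-methoxy-N-methylprop-2-enamide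
Conditions: LiCl, DBU, MeCN, rt
Reagents that add atoms: none (both partners are reactants)
Why: Horner–Wadsworth–Emmons olefination under Masamune–Roush conditions gives the E-enamide and is mild enough for the aryl silyl ether.

**Step 14**
Reactants: 16, the aryl bromide; 19, the Weinreb amide
Product: 20, hexasilyl epicalyxin B (ring-A 2′,4′-bis-OTBS, 4-OTBS on the chalcone B ring, OTIPS on the C7 aryl, OTBS on C3 and on the C1 aryl)
Conditions: t-BuLi (2.0 equiv), THF, −78 °C, 10 min; then 19 (1.5 equiv), −78 → −40 °C; NH4Cl
Reagents that add atoms: none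
Why: Bromine–lithium exchange followed by Weinreb ketone synthesis (the chelated tetrahedral intermediate prevents over-addition) forms the aryl–C(=O) bond and delivers the E-chalcone directly; keeping the temperature at or below −40 °C avoids silyl migration and deprotonation at C7.

**Step 15**
Reactants: 20, hexasilyl epicalyxin B
Product: 21, epicalyxin B
Conditions: TBAF/AcOH (1:1, excess), THF, 0 °C → rt
Reagents that add atoms: none
Why: Fluoride-mediated global desilylation; the acetic acid buffer suppresses base-induced chalcone-to-flavanone cyclisation, and no strong acid is used, so the acid-labile C7–aryl bond is not ionised.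

## Compound list

1 | 5-methoxyresorcinol | COc1cc(O)cc(O)c1 | starting material
2 | 1-methoxy-3,5-bis(methoxymethoxy)benzene | COCOc1cc(OC)cc(OCOC)c1 | intermediate
3 | 4-hydroxybenzaldehyde | O=Cc1ccc(O)cc1 | starting material
4 | 4-[(triisopropylsilyl)oxy]benzaldehyde | O=Cc1ccc(O[Si](C(C)C)(C(C)C)C(C)C)cc1 | intermediate
5 | (±)-[4-methoxy-2,6-bis(methoxymethoxy)phenyl]{4-[(triisopropylsilyl)oxy]phenyl}methanol | COCOc1cc(OC)cc(OCOC)c1C(O)c1ccc(O[Si](C(C)C)(C(C)C)C(C)C)cc1 | intermediate
6 | (±)-5-methoxy-2-(methoxy{4-[(triisopropylsilyl)oxy]phenyl}methyl)benzene-1,3-diol | COc1cc(O)c(C(OC)c2ccc(O[Si](C(C)C)(C(C)C)C(C)C)cc2)c(O)c1 | intermediate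
7 | methyl 3-(4-hydroxyphenyl)propanoate | COC(=O)CCc1ccc(O)cc1 | starting material
8 | methyl 3-{4-[(tert-butyldimethylsilyl)oxy]phenyl}propanoate | COC(=O)CCc1ccc(O[Si](C)(C)C(C)(C)C)cc1 | intermediate
9 | 3-{4-[(tert-butyldimethylsilyl)oxy]phenyl}propanal | O=CCCc1ccc(O[Si](C)(C)C(C)(C)C)cc1 | intermediate
10 | allenylboronic acid pinacol ester | C=C=CB1OC(C)(C)C(C)(C)O1 | starting material
11 | (3S)-1-{4-[(tert-butyldimethylsilyl)oxy]phenyl}hex-5-yn-3-ol | C#CC[C@@H](O)CCc1ccc(O[Si](C)(C)C(C)(C)C)cc1 | intermediate
12 | tert-butyl({(3S)-1-[4-(tert-butyldimethylsilyloxy)phenyl]hex-5-yn-3-yl}oxy)dimethylsilane | C#CC[C@@H](O[Si](C)(C)C(C)(C)C)CCc1ccc(O[Si](C)(C)C(C)(C)C)cc1 | intermediate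
13 | diethyl [(1E,4S)-4-(TBSO)-6-{4-(TBSO)phenyl}hex-1-en-1-yl]boronate | CCOB(OCC)/C=C/C[C@@H](O[Si](C)(C)C(C)(C)C)CCc1ccc(O[Si](C)(C)C(C)(C)C)cc1 | intermediate
14 | 2-{(1R,2E,5S)-5-(TBSO)-7-[4-(TBSO)phenyl]-1-[4-(TIPSO)phenyl]hept-2-en-1-yl}-5-methoxybenzene-1,3-diol | COc1cc(O)c([C@H](/C=C/C[C@@H](O[Si](C)(C)C(C)(C)C)CCc2ccc(O[Si](C)(C)C(C)(C)C)cc2)c2ccc(O[Si](C(C)C)(C(C)C)C(C)C)cc2)c(O)c1 | intermediate
15 | 1,3-bis-O-TBS ether of 14 | COc1cc(O[Si](C)(C)C(C)(C)C)c([C@H](/C=C/C[C@@H](O[Si](C)(C)C(C)(C)C)CCc2ccc(O[Si](C)(C)C(C)(C)C)cc2)c2ccc(O[Si](C(C)C)(C(C)C)C(C)C)cc2)c(O[Si](C)(C)C(C)(C)C)c1 | intermediate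
16 | 4-bromo derivative of 15 (Br between OMe and OTBS) | COc1cc(O[Si](C)(C)C(C)(C)C)c([C@H](/C=C/C[C@@H](O[Si](C)(C)C(C)(C)C)CCc2ccc(O[Si](C)(C)C(C)(C)C)cc2)c2ccc(O[Si](C(C)C)(C(C)C)C(C)C)cc2)c(O[Si](C)(C)C(C)(C)C)c1Br | intermediate
17 | 4-[(tert-butyldimethylsilyl)oxy]benzaldehyde | O=Cc1ccc(O[Si](C)(C)C(C)(C)C)cc1 | starting material
18 | diethyl {2-[methoxy(methyl)amino]-2-oxoethyl}phosphonate | CCOP(=O)(CC(=O)N(C)OC)OCC | starting material
19 | (2E)-3-{4-[(tert-butyldimethylsilyl)oxy]phenyl}-N-methoxy-N-methylprop-2-enamide | CON(C)C(=O)/C=C/c1ccc(O[Si](C)(C)C(C)(C)C)cc1 | intermediate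
20 | hexasilyl epicalyxin B | COc1cc(O[Si](C)(C)C(C)(C)C)c([C@H](/C=C/C[C@@H](O[Si](C)(C)C(C)(C)C)CCc2ccc(O[Si](C)(C)C(C)(C)C)cc2)c2ccc(O[Si](C(C)C)(C(C)C)C(C)C)cc2)c(O[Si](C)(C)C(C)(C)C)c1C(=O)/C=C/c1ccc(O[Si](C)(C)C(C)(C)C)cc1 | intermediate
21 | epicalyxin B | COc1cc(O)c([C@H](/C=C/C[C@@H](O)CCc2ccc(O)cc2)c2ccc(O)cc2)c(O)c1C(=O)/C=C/c1ccc(O)cc1 | target

## Summary

**Total steps:** 15.
**Longest linear sequence:** 10 (steps 5 → 6 → 7 → 8 → 9 → 10 → 11 → 12 → 14 → 15, from methyl 3-(4-hydroxyphenyl)propanoate).

**Three steps most likely to fail, with fallbacks**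

1. **Step 10 (proposed new o-quinone-methide alkenylation).**
   - Risks: racemic background transfer from non-BINOL-bound aryloxyboronates; Friedel–Crafts oligomerisation of the very electron-rich o-quinone methide; erosion of ee if the o-quinone-methide geometry is not controlled.
   - Fallback (known chemistry, different bond-forming logic): set C7 by 1,3-chirality transfer in an aromatic Claisen rearrangement. Mitsunobu-etherify (inversion) the 4-OH of commercial 2′,4′-dihydroxy-6′-methoxyacetophenone with the (3S,5S,6E)-allylic alcohol ArCH=CH–CH(OH)–CH2–CH(OTBS)–CH2CH2Ar, with C5 set by CBS reduction of the enone. Eu(fod)3-promoted [3,3] shift to C3′ then goes through a chair transition state (5R ether → 7R, E-alkene). Finish by Claisen–Schmidt condensation and deprotection.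

2. **Step 14 (Br–Li exchange and Weinreb acylation).**
   - Risks: O→C silyl migration in the ortho-silyloxy aryllithium; proton transfer from the acidic C7–H; sluggish addition of a di-ortho-substituted aryllithium.
   - Fallback: avoid organolithium chemistry. Stille-couple 16 with tributyl(1-ethoxyvinyl)stannane and hydrolyse the enol ether briefly to the aryl methyl ketone. Then build the enone by LiHMDS aldol with 17 and MsCl/Et3N dehydration to reach 20.

3. **Step 4 (acidic MOM removal to the labile ether 6).**
   - Risks: retro-Friedel–Crafts loss of the aldehyde; self-condensation of the benzhydryl cation with the free resorcinol ring.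
   - Fallback: make the precursor without exposing a benzhydryl centre to acid. Formylate 2 (n-BuLi, then DMF) and remove the MOM groups at the robust aldehyde stage to give 2,6-dihydroxy-4-methoxybenzaldehyde. Add excess 4-(TIPSO)phenylmagnesium bromide and use the resulting free o-hydroxybenzhydrol directly, with molecular sieves, as the o-quinone-methide precursor in step 10.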